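Each new flask is read at 15 h, and that reading is what we must forecast as c(added ligand) changes.

in all of them: solid substrate 0.073 M; reagent 0.292 M; free catalyst 11 mM

|  | added ligand | remark | time |
|---|---|---|---|
| grey | 7.7 mM | run made earlier |  |
| teal | 26 mM | run made earlier |  |
| red | 67 mM | run made earlier |  |
| Thursday's | 10 mM |  | 15 h |
| Saturday's | 20 mM |  | 15 h |
| Friday's | 40 mM |  | 15 h |
| Tuesday's | 80 mM |  | 15 h |

| run | time / h | product / % |
|---|---|---|
| grey | 2.00 | 11.5 |
| grey | 5.00 | 43.1 |
| grey | 10.0 | 77.9 |
| grey | 15.0 | 95.1 |
| teal | 4.00 | 31.7 |
| teal | 8.00 | 66.3 |
| teal | 12.0 | 87.5 |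
| teal | 15.0 | 94.5 |
| red | 1.33 | 5.9 |
| red | 3.00 | 21.6 |
| red | 6.00 | 49.3 |
| red | 15.0 | 91.2 |

(scatter of a reading: 1 percentage point)

- solid, in amounts per volume of the solution: solid substrate
- reactions considered so far: reagent + free catalyst -> catalyst intermediate A; solid substrate <-> starting material; catalyst intermediate A -> by-product + catalyst intermediate B; catalyst intermediate C -> free catalyst + product; free catalyst + added ligand <-> idle complex; starting material + catalyst intermediate B -> catalyst intermediate C
- at the start none of the solid substrate is in solution
- "hardly changes" means that all values lie within two and a half points (for a concentration: within two and a half percent of the largest)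

* amount of product at the end, in percent of the solid substrate charged for Thursday's, Saturday's, Friday's, Tuesday's, in this order
* how that number moves from the first to the last of them (falls all the way / falls, then rises / hardly changes / rises all the way / rises, then falls)

Two numbers seem to clash. From the grey run to the red run, c(added ligand) rises from 7.7 mM to 67 mM, and the reading at 15.0 h falls by 3.9 percentage points. But at 6.00 h the red run stands at 49.3%, and the grey run, interpolated between its readings, at 50.1%. That gap is 0.76 points.

We reckon in hours of lag. Over its last two readings, the teal run's share short of product falls from 12.5% to 5.50%. So, as read from these two scattered readings, that share halves about every 2.53 h; this tail half-life, read as pseudo-first-order, is what we carry.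

At the grey run's mid-course pace, the red gap is a lag of 0.109 h. A slowdown by a fixed share stretches a lag in proportion to time, so it becomes 0.273 h at 15.0 h. That is 0.108 tail half-lives, worth 0.41 points on the teal run's shortfall of 5.50%.

The end gap of 3.9 points would need a lag of 2.59 h, or 1.04 h at 6.00 h, against the 0.109 h read there. We therefore trust mid-course and read the end gap as inflated by the scatter of 1 point per reading. Scaled to 10 mM through 80 mM, our span is 0.48 points, so we expect the row to hardly change, near 93.6%.

The forecast differs on the shape. It gives 94.9%, 94.3%, 93% and 90.3%, and “The total drop of about 4.5 points exceeds 2.5”, so its answer is falls all the way.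

The flasks give 93.9%, 93.7%, 93.4% and 92.7%, so the shape is: hardly changes.

reagent + free catalyst → catalyst intermediate A (k = 99.0 L mol⁻¹ h⁻¹); solid substrate ⇌ starting material, rate k2*(cs2 - [starting material]) while solid is left; crystals form when [starting material] > cs2 (solubility = 0.0540 M, k = 1.60 h⁻¹); catalyst intermediate A → by-product + catalyst intermediate B (k = 2.60 h⁻¹); catalyst intermediate C → free catalyst + product (k = 2.50 h⁻¹); free catalyst + added ligand ⇌ idle complex, settled at all times (K = 34.0 L mol⁻¹); starting material + catalyst intermediate B → catalyst intermediate C (k = 30.0 L mol⁻¹ h⁻¹) At 15.0 h, Tuesday's flask holds 1.81% of the catalyst charged as idle complex. Thursday's flask stands 6.10% short of product at that time. With the tail half-life of 2.53 h read from the teal run, Tuesday's shortfall of 1.2 points against Thursday's reckons as a lag of about 0.718 h.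

The runs were computed for an exercise; the scatter is artificial.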